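For early times the alpha run gives readings of two products, X and E, so my working reckoning treats them as two exits for D and follows the share each takes.

| flask | D | J | remark | time |
|---|---|---|---|---|
| alpha | 1.5 M | 1.65 M | the very flask that is asked about, followed so far |  |
| zeta | 1.5 M | 2.5 M | run made earlier |  |
| flask | 1.5 M | 1.65 M |  | 4.0 min |

alpha run (percent of the D charged)

| time / s | E / % | X / % |
|---|---|---|
| 12.0 | 4.9 | 44.6 |
| 25.0 | 9.9 | 62.3 |
| 40.0 | 12.9 | 70.0 |
| 50.0 | 12.5 | 71.4 |
| 60.0 | 12.7 | 74.0 |
| 80.0 | 16.1 | 77.6 |

zeta run (percent of the D charged)

| time / min | E / % | X / % |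
|---|---|---|
| 0.667 | 7.5 | 86.2 |
| 1.33 | 11.5 | 91.2 |
| 2.00 | 8.6 | 90.6 |
| 2.50 | 9.6 | 90.2 |
| 3.00 | 8.3 | 91.5 |
| 4.00 | 10.3 | 90.8 |

(scatter of a reading: 1 percentage point)

- the numbers in the tables scatter by 1 percentage point (one standard deviation)
- a reading or a percentage of X counts all its forms, free or not

1. ratio of E to X at 0.30 s
2. ratio of E to X at 8.0 s
3. ratio of E to X at 4.0 min

My working model is this: D leaves to X at a rate proportional to c_D·c_J, or to E at a rate proportional to c_D, and I assume E costs one J as well. Define K as the c_J at which the two exits run equal, what you would call a half-saturation constant. The share of D going to E is then K/(c_J + K), and the momentary ratio of E to X is K/c_J. Reckoning with the J left gives: E so far = K·ln[(charged J + K)/(c_J now + K)].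

The zeta run supplies K. Its E readings from 1.33 min on average 0.145 M, and its c_J ends at 1.00 M, so one pass of substitution gives K = 0.174 M.

Now run the alpha flask slowly. In the first instants c_J stands at its charge, well above K, so E should take 9.56% of the D and the ratio should start at 0.106. That assumes E appears without delay, and the earliest reading is at 12.0 s, so I hold this value loosely.

At 40.0 s the readings, on my assumption of one J per product, leave c_J at 0.406 M, and my model puts E's share at 30.0%. The rule gives E 13.3% there, against 12.9% read.

At 80.0 s the readings of E and X together leave 6.30% of the D uncounted. I therefore reckon the end with D, the limiting reagent, used up and c_J at 0.150 M, below K. That gives E = 0.301 M and a ratio of 0.251 at 4.0 min.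

The forecast says 0.11, 0.125 and 0.205, reading a ratio that climbs “as J is used up”, and its last value stands below mine.

The flask gives 0.00708, 0.0888 and 0.234, under both my start value and my end value.

    G ⇌ X, rate k1*(cs1 - [X]) while solid is left; crystals form when [X] > cs1 (solubility = 0.350 M, k = 0.518 s⁻¹)
    D + J → X (k = 0.0442 M⁻¹ s⁻¹)
    J + L → E (k = 0.284 M⁻¹ s⁻¹)
    D ⇌ L (K = 2.17, k = 0.00769 s⁻¹)

The climb is read from one comparison: a run with c_J held at its charge ends at 0.105, against 0.234 as it stands, so the shrinking supply of J lifts the ratio. For a held c_J, K over the charge gives 0.106. Take a neighbour flask, with 0.60 M of D and the same J: c_J ends near 1.05 M, far above K, so the rule gives E = 0.0696 M and a ratio of 0.131. The simulation gives 0.129.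

The earlier runs and the new flask were generated by integration on assumed constants; noise was put on by code.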